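The east run stalled early despite its 22 mM of salt, so I had to decide whether the next flask needed that much or could do with half of it.

the same everywhere: substrate 10 mM; spent carrier 0.57 mM

| run | salt in the second phase | remark | time | volume of the second phase over the first |
|---|---|---|---|---|
| west | 5.5 mM | run made earlier |  |  |
| east | 22 mM | run made earlier |  |  |
| flask | 11.0 mM |  | 5.0 min | 0.25 |

| run | time / min | substrate / % | product / % |
|---|---|---|---|
| west | 0.250 | 45.9 | 53.5 |
| west | 0.833 | 45.7 | 53.2 |
| west | 1.33 | 46.5 | 53.0 |
| west | 2.00 | 45.9 | 53.5 |
| west | 3.00 | 44.5 | 53.4 |
| west | 4.00 | 45.1 | 53.6 |
| west | 5.00 | 46.1 | 53.3 |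
| east | 0.250 | 7.6 | 88.0 |
| east | 0.833 | 5.7 | 88.4 |
| east | 1.33 | 5.5 | 88.5 |
| east | 2.00 | 6.3 | 89.1 |
| east | 3.00 | 5.7 | 89.0 |
| east | 4.00 | 6.0 | 88.1 |
| east | 5.00 | 5.4 | 89.7 |

(readings scatter by 0.5 percentage points)

- in the second phase: salt in the second phase, spent salt in the second phase; everything else is in the first
- charges count per volume of the first phase; a concentration in a rate is the amount of a species over the volume of its own phase; every rate counts per litre of the first phase
- reactions considered so far: spent carrier + salt in the second phase <-> fresh carrier + spent salt in the second phase; substrate + fresh carrier -> product + spent carrier; product + fresh carrier -> spent catalyst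
- the earlier runs hold the two phases in the same ratio of volumes as the flask asked about

1. conversion of substrate at 5.0 min
2. amount of product at 5.0 min, in percent of the substrate charged

West turned 5.39 mM of substrate on 5.5 mM of salt, so I took salt as its limiting reagent. Over its last three readings east held substrate at 5.70% and product at 88.9%. That left 0.537 mM missing from the east balance, close to the 0.57 mM of spent carrier charged, so I read the stall as carrier lost to product.

Let s be the death ratio, how much faster fresh carrier reacts with product than with substrate at equal concentration (a selectivity factor). Each small fractional fall in substrate then destroys s times the product present. Taking product as the substrate lost and adding up the falls gives C/S = s·f, where C is carrier charged, S is substrate charged, a is the fraction of substrate left and f = ln(1/a) − 1 + a. The east reading gives s = 0.0297.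

Salt does not enter this sum, so the flask, with east's S and C, should stall at east's a if its salt lasts. Each substrate turned costs one salt and each carrier lost one more, so the flask needs 10.0 mM, less than its 11.0 mM. I kept 11.0 mM and expected 94.3% conversion and 88.6% product.

The forecast gave 94% (91.5% to 95%) and 88.6% (86% to 90%), holding that “the carrier should die before the salt runs out”.

The flask gave 94.4% conversion and 88.7% product, with 9.0% of its salt left and spent catalyst at >99.9% of the catalyst charged after 5.00 min.

    spent carrier + salt in the second phase ⇌ fresh carrier + spent salt in the second phase (K = 0.861, k = 597 /M/s)
    substrate + fresh carrier → product + spent carrier (k = 1120 /M/s)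
    product + fresh carrier → spent catalyst (k = 34.2 /M/s)

A neighbouring flask was charged with 0.34 mM of spent carrier, its other charges and its time as in the flask. With the same s, f must equal 1.15. A first value from a = exp(−(1 + f − a)), starting from nothing and put back in two more times, gave 13.3% of substrate left in the neighbour. That meant 83.3% product and a salt need of 9.01 mM. The neighbour gave 86.5% conversion and 83.1% product, and it kept 18% of its salt.

Readings and results stem from a simulated flask from invented constants; scatter was added.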